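**Plan**
- Ring A carries oxygen on C5, C7 and C8, so its carbons C5–C8 correspond to a 1,1,3,4-tetraoxygenated butadiene and its fused bond C4a–C8a to the unsubstituted C5=C6 edge of a 4-pyranone (ring C).
- Retrosynthesis: remove the 8-acetyl group and the benzyl ethers, cut C4a–C5 and C8–C8a back to a 5-bromo-4-pyranone and a silyl ketene acetal diene, then cut the C2–aryl bond and the C–Br bond of the pyranone.
- Forward: ring C is bought as 3-hydroxy-4-pyranone, ring B is joined to C2 by Suzuki coupling, bromine is placed on the future C4a, and ring A is closed last by a one-flask formal [4+2] annulation that aromatises by loss of HBr and methanol.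
- The diene comes from methyl 4-chloroacetoacetate and allyl alcohol; its allyl ether singles out O8 for the acetate.
- The target has no stereocentre; the sp3 centres that arise during the annulation vanish on aromatisation.

Key step: step 8

Remark: the diene 13 is drawn as its (1Z,3Z) isomer, but both of its double bonds end up in the aromatic ring, so a mixture of geometric isomers should serve equally; 3-hydroxy-4H-pyran-4-one is taken as a purchasable material.

**Route**

Step 1
Reactants: 1 3-hydroxy-4H-pyran-4-one (pyromeconic acid)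
Product: 2 2-bromo-3-hydroxy-4H-pyran-4-one
Conditions: NBS (1.0 equiv), MeCN, 0 → 23 °C
Reagents that add atoms: N-bromosuccinimide, O=C1CCC(=O)N1Br
Why: Electrophilic bromination should occur ortho to the enolic hydroxyl at C2, the position at which 3-hydroxy-4-pyranones such as kojic and pyromeconic acid take up electrophiles (halogenation, hydroxyalkylation, aminomethylation).

Step 2
Reactants: 2 2-bromo-3-hydroxy-4H-pyran-4-one; 3 benzyl bromide
Product: 4 3-(benzyloxy)-2-bromo-4H-pyran-4-one
Conditions: K2CO3, DMF, 23 °C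
Reagents that add atoms: none
Why: Williamson etherification of the acidic enolic hydroxyl under carbonate conditions is the usual protection of 3-hydroxy-4-pyranones and avoids alkoxide bases that would displace the vinylogous acyl bromide.

Step 3
Reactants: 4 3-(benzyloxy)-2-bromo-4H-pyran-4-one; 5 [4-(benzyloxy)phenyl]boronic acid
Product: 6 3-(benzyloxy)-2-[4-(benzyloxy)phenyl]-4H-pyran-4-one
Conditions: Pd(PPh3)4 (5 mol %), K3PO4, 1,4-dioxane/H2O, 85 °C
Reagents that add atoms: none
Why: Suzuki–Miyaura coupling, in which the C2–Br bond of the 2-halo-4-pyranone behaves as a vinylogous acyl halide and adds readily to zerovalent palladium, as 2-halochromones do in flavone syntheses.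

Step 4
Reactants: 6 3-(benzyloxy)-2-[4-(benzyloxy)phenyl]-4H-pyran-4-one
Product: 8 3-(benzyloxy)-2-[4-(benzyloxy)phenyl]-5-bromo-4H-pyran-4-one, via 5,6-dibromide 7 (not isolated)
Conditions: Br2 (1.05 equiv), CH2Cl2, −20 → 0 °C; then Et3N, 0 → 23 °C
Reagents that add atoms: bromine, BrBr
Why: Bromine adds across the enol-ether-like C5=C6 bond and triethylamine removes the acidic C5 proton with E1cB loss of the C6 bromide (addition–elimination α-bromination of a vinylogous ester, as in the preparation of 3-bromochromones), which leaves bromine on the future C4a.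

Step 5
Reactants: 9 methyl 4-chloro-3-oxobutanoate; 10 allyl alcohol
Product: 11 methyl 4-(allyloxy)-3-oxobutanoate
Conditions: NaH (2.2 equiv), THF, 0 → 23 °C; then 1 M HCl
Reagents that add atoms: none
Why: Williamson-type SN2 displacement of the α′-chloride by sodium allyloxide while the β-keto ester is held as its sodium enolate, the standard route to 4-alkoxyacetoacetates.

Step 6
Reactants: 11 methyl 4-(allyloxy)-3-oxobutanoate
Product: 12 methyl (2E)-4-(allyloxy)-3-methoxybut-2-enoate
Conditions: HC(OMe)3, H2SO4 (cat.), MeOH, 23 °C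
Reagents that add atoms: trimethyl orthoformate, COC(OC)OC
Why: Acid-catalysed ketalisation with the orthoformate and loss of methanol should give the conjugated (E)-β-methoxy enoate, the thermodynamic enol ether, as with other acetoacetates.

Step 7
Reactants: 12 methyl (2E)-4-(allyloxy)-3-methoxybut-2-enoate
Product: 13 (1Z,3Z)-4-(allyloxy)-1,3-dimethoxy-1-[(trimethylsilyl)oxy]buta-1,3-diene
Conditions: LiN(i-Pr)2, Me3SiCl (in situ quench), THF, −78 °C; used crude
Reagents that add atoms: chlorotrimethylsilane, C[Si](C)(C)Cl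
Why: γ-Deprotonation of a β-methoxy enoate and O-silylation of the dienolate is the established preparation of 1,3-dialkoxy-1-silyloxybutadienes, and the silyl chloride already present at −78 °C should trap the dienolate before a [2,3]-Wittig shift of the allyl ether.

Step 8
Reactants: 8 3-(benzyloxy)-2-[4-(benzyloxy)phenyl]-5-bromo-4H-pyran-4-one; 13 (1Z,3Z)-4-(allyloxy)-1,3-dimethoxy-1-[(trimethylsilyl)oxy]buta-1,3-diene
Product: 16 8-(allyloxy)-3-(benzyloxy)-2-[4-(benzyloxy)phenyl]-5-hydroxy-7-methoxy-4H-chromen-4-one, via silyloxypyrylium triflate 14 (not isolated), via Michael adduct 15 (not isolated)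
Conditions: t-BuMe2SiOTf (1.2 equiv), CH2Cl2, 23 °C, 1 h; 13 (1.5 equiv), 2,6-lutidine (0.3 equiv), −78 → −40 °C; Bu4NF (4 equiv, THF), −78 → 23 °C; aq. NH4Cl
Reagents that add atoms: none
Why: Proposed new method: O-silylation of the pyranone carbonyl of 8 gives the 4-silyloxypyrylium ion 14, and the allyloxy-bearing terminus (C4) of the silyl dienolate 13 adds to its only free α-position, C6, in a vinylogous Mukaiyama–Michael reaction that forms the C8–C8a bond and leaves the 2H-pyran silyl enol ether 15 with an (E)-β-methoxy enoate side chain. Fluoride then releases the α-bromo enolate, whose bromine-bearing carbon acylates the ester in a 6-(enolexo)-exo-trig Dieckmann closure (C4a–C5 bond, ring A); deprotonation at C8, loss of bromide from C4a and loss of the C8a proton aromatise the ring with no oxidant, and if bromide leaves first the 6-alkylpyranone closes through its vinylogous enolate to the same phenoxide. The closest known reactions are the addition of silyl enol ethers to 4-silyloxypyrylium and 4-silyloxybenzopyrylium triflates, the regioselective annulation of 1,3-dialkoxy-1-silyloxybutadienes onto bromoquinones with loss of HBr and methanol, and Michael–Dieckmann annulations of the Hauser–Kraus type that aromatise by expelling a leaving group; none has been run on a 3-bromo-4-pyranone. No stereocentre is kept: the two sp3 centres of 15 and the transient ring-fusion centre all become aromatic carbons. The step needs one regiochemistry, diene C4 to pyranone C6 and ester carbon to C5, which is secured by the pyrylium polarity (C2 is shielded and deactivated by the 4-benzyloxyphenyl group, C4 carries the silyloxy group), by the γ-selectivity of silyl dienolates, and by the bromine atom, which blocks C4a against retro-oxa-Michael opening of ring C until it departs as the leaving group that sets the aromatic oxidation level.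

Step 9
Reactants: 16 8-(allyloxy)-3-(benzyloxy)-2-[4-(benzyloxy)phenyl]-5-hydroxy-7-methoxy-4H-chromen-4-one
Product: 17 3-(benzyloxy)-2-[4-(benzyloxy)phenyl]-5,8-dihydroxy-7-methoxy-4H-chromen-4-one
Conditions: Pd(PPh3)4 (5 mol %), morpholine, THF, 23 °C, argon
Reagents that add atoms: none
Why: Tsuji–Trost deallylation, in which zerovalent palladium ionises the aryl allyl ether to a π-allyl complex that morpholine captures, should leave the benzyl and methyl ethers untouched.

Step 10
Reactants: 17 3-(benzyloxy)-2-[4-(benzyloxy)phenyl]-5,8-dihydroxy-7-methoxy-4H-chromen-4-one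
Product: 18 3-(benzyloxy)-2-[4-(benzyloxy)phenyl]-5-hydroxy-7-methoxy-4-oxo-4H-chromen-8-yl acetate
Conditions: Ac2O (1.05 equiv), pyridine, CH2Cl2, 0 °C, argon
Reagents that add atoms: acetic anhydride, CC(=O)OC(C)=O
Why: Chemoselective O-acylation should favour O8 because the 5-hydroxyl is locked in a hydrogen bond to the C4 carbonyl and is far less nucleophilic than the free 8-hydroxyl towards one equivalent of anhydride at 0 °C.

Step 11
Reactants: 18 3-(benzyloxy)-2-[4-(benzyloxy)phenyl]-5-hydroxy-7-methoxy-4-oxo-4H-chromen-8-yl acetate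
Product: 19 3,5-dihydroxy-2-(4-hydroxyphenyl)-7-methoxy-4-oxo-4H-chromen-8-yl acetate (pollenitin 8-acetate)
Conditions: H2 (1 atm), Pd/C (10 wt % palladium on carbon), EtOAc/THF, 23 °C
Reagents that add atoms: none
Why: Hydrogenolysis of the two benzyl ethers under neutral, non-nucleophilic conditions should leave the aryl acetate, the methyl ether and the chromone C2=C3 bond intact.

**Compound list**
1 | 3-hydroxy-4H-pyran-4-one (pyromeconic acid) | O=c1ccocc1O | starting material
2 | 2-bromo-3-hydroxy-4H-pyran-4-one | O=c1ccoc(Br)c1O | intermediate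
3 | benzyl bromide | BrCc1ccccc1 | starting material
4 | 3-(benzyloxy)-2-bromo-4H-pyran-4-one | O=c1ccoc(Br)c1OCc1ccccc1 | intermediate
5 | [4-(benzyloxy)phenyl]boronic acid | OB(O)c1ccc(OCc2ccccc2)cc1 | starting material
6 | 3-(benzyloxy)-2-[4-(benzyloxy)phenyl]-4H-pyran-4-one | O=c1ccoc(-c2ccc(OCc3ccccc3)cc2)c1OCc1ccccc1 | intermediate
7 | 3-(benzyloxy)-2-[4-(benzyloxy)phenyl]-5,6-dibromo-5,6-dihydro-4H-pyran-4-one (racemic, mixture of cis and trans isomers; not isolated) | O=C1C(Br)C(Br)OC(-c2ccc(OCc3ccccc3)cc2)=C1OCc1ccccc1 | intermediate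
8 | 3-(benzyloxy)-2-[4-(benzyloxy)phenyl]-5-bromo-4H-pyran-4-one | O=c1c(Br)coc(-c2ccc(OCc3ccccc3)cc2)c1OCc1ccccc1 | intermediate
9 | methyl 4-chloro-3-oxobutanoate (methyl 4-chloroacetoacetate) | COC(=O)CC(=O)CCl | starting material
10 | allyl alcohol (prop-2-en-1-ol) | C=CCO | starting material
11 | methyl 4-(allyloxy)-3-oxobutanoate | COC(=O)CC(=O)COCC=C | intermediate
12 | methyl (2E)-4-(allyloxy)-3-methoxybut-2-enoate | COC(=O)/C=C(/OC)COCC=C | intermediate
13 | (1Z,3Z)-4-(allyloxy)-1,3-dimethoxy-1-[(trimethylsilyl)oxy]buta-1,3-diene | CO/C(O[Si](C)(C)C)=C/C(OC)=C/OCC=C | intermediate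
14 | 3-(benzyloxy)-2-[4-(benzyloxy)phenyl]-5-bromo-4-[(tert-butyldimethylsilyl)oxy]pyrylium trifluoromethanesulfonate (not isolated) | CC(C)(C)[Si](C)(C)Oc1c(Br)c[o+]c(-c2ccc(OCc3ccccc3)cc2)c1OCc1ccccc1.[O-]S(=O)(=O)C(F)(F)F | intermediate
15 | methyl (2E)-4-(allyloxy)-4-{5-(benzyloxy)-6-[4-(benzyloxy)phenyl]-3-bromo-4-[(tert-butyldimethylsilyl)oxy]-2H-pyran-2-yl}-3-methoxybut-2-enoate (racemic, mixture of diastereomers at the two sp3 carbons; not isolated) | COC(=O)/C=C(/OC)C(OCC=C)C1OC(-c2ccc(OCc3ccccc3)cc2)=C(OCc2ccccc2)C(O[Si](C)(C)C(C)(C)C)=C1Br | intermediate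
16 | 8-(allyloxy)-3-(benzyloxy)-2-[4-(benzyloxy)phenyl]-5-hydroxy-7-methoxy-4H-chromen-4-one | COc1cc(O)c2c(=O)c(OCc3ccccc3)c(-c3ccc(OCc4ccccc4)cc3)oc2c1OCC=C | intermediate
17 | 3-(benzyloxy)-2-[4-(benzyloxy)phenyl]-5,8-dihydroxy-7-methoxy-4H-chromen-4-one | COc1cc(O)c2c(=O)c(OCc3ccccc3)c(-c3ccc(OCc4ccccc4)cc3)oc2c1O | intermediate
18 | 3-(benzyloxy)-2-[4-(benzyloxy)phenyl]-5-hydroxy-7-methoxy-4-oxo-4H-chromen-8-yl acetate | COc1cc(O)c2c(=O)c(OCc3ccccc3)c(-c3ccc(OCc4ccccc4)cc3)oc2c1OC(C)=O | intermediate
19 | 3,5-dihydroxy-2-(4-hydroxyphenyl)-7-methoxy-4-oxo-4H-chromen-8-yl acetate (pollenitin 8-acetate; achiral) | COc1cc(O)c2c(=O)c(O)c(-c3ccc(O)cc3)oc2c1OC(C)=O | target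

**Count**
Total steps: 11. Longest linear sequence: 8 steps (steps 1–4 and 8–11, from 1); the diene branch (steps 5–7) joins at step 8.

**Steps most likely to fail**

Step 8 (annulation). Three processes could defeat it: reversal of the Michael addition once fluoride frees the enolate, halophilic loss of bromine from the α-bromo-β-diketone before ring A aromatises, and opening of ring C by expulsion of O1. The fallback takes ring A ready-made from a flavonol and introduces only the 8-oxygen, by known chemistry. It sets out from benzyl bromide 3: commercially available rhamnocitrin (3,5-dihydroxy-2-(4-hydroxyphenyl)-7-methoxy-4H-chromen-4-one, COc1cc(O)c2c(=O)c(O)c(-c3ccc(O)cc3)oc2c1) would be benzylated with 3 (2.2 equiv, K2CO3, DMF), which spares the chelated 5-hydroxyl and should give 3-(benzyloxy)-2-[4-(benzyloxy)phenyl]-5-hydroxy-7-methoxy-4H-chromen-4-one F1. Elbs persulfate oxidation (K2S2O8, aq. KOH/pyridine, 5–20 °C) attacks the position para to the 5-phenoxide, C8, and should give potassium 3-(benzyloxy)-2-[4-(benzyloxy)phenyl]-5-hydroxy-7-methoxy-4-oxo-4H-chromen-8-yl sulfate F2. Hydrolysis of the sulfate ester (dilute HCl, Na2SO3, 80 °C) would release diol 17, where the route is rejoined before step 10.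

Step 7 (diene formation). The γ-allyloxy dienolate may undergo [2,3]-Wittig rearrangement before it is silylated, and the allyl vinyl ether of the diene may undergo a [3,3] shift or hydrolyse on handling. The fallback sets out from methyl 4-chloroacetoacetate 9 and replaces the allyl ether by a 4-methoxybenzyl ether, which has neither sigmatropic pathway. Compound 9 with 4-methoxybenzyl alcohol (COc1ccc(CO)cc1) and NaH should give methyl 4-[(4-methoxybenzyl)oxy]-3-oxobutanoate F3. HC(OMe)3 with a trace of p-toluenesulfonic acid should give methyl (2E)-3-methoxy-4-[(4-methoxybenzyl)oxy]but-2-enoate F4. LiN(i-Pr)2/Me3SiCl should give (1Z,3Z)-1,3-dimethoxy-4-[(4-methoxybenzyl)oxy]-1-[(trimethylsilyl)oxy]buta-1,3-diene F5. The annulation of step 8 with pyranone 8 would then pass through pyrylium salt 14 and methyl (2E)-4-{5-(benzyloxy)-6-[4-(benzyloxy)phenyl]-3-bromo-4-[(tert-butyldimethylsilyl)oxy]-2H-pyran-2-yl}-3-methoxy-4-[(4-methoxybenzyl)oxy]but-2-enoate F6 to 3-(benzyloxy)-2-[4-(benzyloxy)phenyl]-5-hydroxy-7-methoxy-8-[(4-methoxybenzyl)oxy]-4H-chromen-4-one F7. CF3CO2H/Et3SiH in CH2Cl2 at 0 °C should remove the 4-methoxybenzyl group without touching the benzyl ethers, returning to the route at diol 17.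

Step 10 (selective acetylation). Acetylation may spill over to the chelated 5-hydroxyl, and the free 5,8-hydroquinone may be oxidised by air to the quinone before it is acylated. The fallback sets out from the annulation product 16 and never exposes a free 5,8-hydroquinone. Forced benzylation of the chelated 5-hydroxyl (benzyl bromide 3, Cs2CO3, DMF, 60 °C) should give 8-(allyloxy)-3,5-bis(benzyloxy)-2-[4-(benzyloxy)phenyl]-7-methoxy-4H-chromen-4-one F8. Deallylation as in step 9 should give 3,5-bis(benzyloxy)-2-[4-(benzyloxy)phenyl]-8-hydroxy-7-methoxy-4H-chromen-4-one F9. Its only free hydroxyl would be acetylated (Ac2O, pyridine, catalytic 4-(dimethylamino)pyridine) to 3,5-bis(benzyloxy)-2-[4-(benzyloxy)phenyl]-7-methoxy-4-oxo-4H-chromen-8-yl acetate F10. Hydrogenolysis as in step 11 would then remove three benzyl groups and arrive at the target 19.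

**Further compounds**
F1 | step 8 | 3-(benzyloxy)-2-[4-(benzyloxy)phenyl]-5-hydroxy-7-methoxy-4H-chromen-4-one | COc1cc(O)c2c(=O)c(OCc3ccccc3)c(-c3ccc(OCc4ccccc4)cc3)oc2c1
F2 | step 8 | potassium 3-(benzyloxy)-2-[4-(benzyloxy)phenyl]-5-hydroxy-7-methoxy-4-oxo-4H-chromen-8-yl sulfate | COc1cc(O)c2c(=O)c(OCc3ccccc3)c(-c3ccc(OCc4ccccc4)cc3)oc2c1OS(=O)(=O)[O-].[K+]
F3 | step 7 | methyl 4-[(4-methoxybenzyl)oxy]-3-oxobutanoate | COC(=O)CC(=O)COCc1ccc(OC)cc1
F4 | step 7 | methyl (2E)-3-methoxy-4-[(4-methoxybenzyl)oxy]but-2-enoate | COC(=O)/C=C(/OC)COCc1ccc(OC)cc1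
F5 | step 7 | (1Z,3Z)-1,3-dimethoxy-4-[(4-methoxybenzyl)oxy]-1-[(trimethylsilyl)oxy]buta-1,3-diene | CO/C(O[Si](C)(C)C)=C/C(OC)=C/OCc1ccc(OC)cc1
F6 | step 7 | methyl (2E)-4-{5-(benzyloxy)-6-[4-(benzyloxy)phenyl]-3-bromo-4-[(tert-butyldimethylsilyl)oxy]-2H-pyran-2-yl}-3-methoxy-4-[(4-methoxybenzyl)oxy]but-2-enoate (racemic, mixture of diastereomers) | COC(=O)/C=C(/OC)C(OCc1ccc(OC)cc1)C1OC(-c2ccc(OCc3ccccc3)cc2)=C(OCc2ccccc2)C(O[Si](C)(C)C(C)(C)C)=C1Br
F7 | step 7 | 3-(benzyloxy)-2-[4-(benzyloxy)phenyl]-5-hydroxy-7-methoxy-8-[(4-methoxybenzyl)oxy]-4H-chromen-4-one | COc1cc(O)c2c(=O)c(OCc3ccccc3)c(-c3ccc(OCc4ccccc4)cc3)oc2c1OCc1ccc(OC)cc1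
F8 | step 10 | 8-(allyloxy)-3,5-bis(benzyloxy)-2-[4-(benzyloxy)phenyl]-7-methoxy-4H-chromen-4-one | COc1cc(OCc2ccccc2)c2c(=O)c(OCc3ccccc3)c(-c3ccc(OCc4ccccc4)cc3)oc2c1OCC=C
F9 | step 10 | 3,5-bis(benzyloxy)-2-[4-(benzyloxy)phenyl]-8-hydroxy-7-methoxy-4H-chromen-4-one | COc1cc(OCc2ccccc2)c2c(=O)c(OCc3ccccc3)c(-c3ccc(OCc4ccccc4)cc3)oc2c1O
F10 | step 10 | 3,5-bis(benzyloxy)-2-[4-(benzyloxy)phenyl]-7-methoxy-4-oxo-4H-chromen-8-yl acetate | COc1cc(OCc2ccccc2)c2c(=O)c(OCc3ccccc3)c(-c3ccc(OCc4ccccc4)cc3)oc2c1OC(C)=O
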